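**Retrosynthetic overview**

- The target is made from its tri-O-benzyl ether alcohol by acetylation and debenzylation; the tetrahydrofuran (the only ring in the target, formed last) is closed by acid cycloetherification of a benzylic carbinol onto a primary alcohol of a triol.
- The triol comes from LiAlH4 reduction of a trans-3-benzyl-4-aroyl-butyrolactone; this lactone is a temporary first ring, made by formaldehyde aldol/lactonisation of a γ-keto imide.
- The γ-keto imide is made by forming the central C8–C8' bond through oxidative heterocoupling of two enolates. Both α-carbons are natural donors; one is oxidised to an electrophilic α-carbonyl radical (enolonium equivalent), and an Evans auxiliary fixes C8'.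
- Ring order: butyrolactone (step 4), opened (step 5), tetrahydrofuran (step 6).

Assumption: 1-[3,4-bis(benzyloxy)phenyl]ethan-1-one is bought as a catalogue chemical. Lignan numbering is used for atoms: C7/C8/C9 = catechol-side ArCH–CH–CH2OAc; C7'/C8'/C9' = guaiacyl-side ArCH2–CH–CH2O.

**Route**

Step 1
Reactants: 1 3-(4-hydroxy-3-methoxyphenyl)propanoic acid
Product: 3 3-[4-(benzyloxy)-3-methoxyphenyl]propanoic acid, via benzyl ester 2 (not isolated)
Conditions: BnBr (2.3 equiv), K2CO3, DMF, 60 °C; then 2 M NaOH, MeOH, 60 °C; HCl to pH 2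
Reagents that add atoms: benzyl bromide BrCc1ccccc1; sodium hydroxide [Na+].[OH-] (supplies the carboxyl oxygen on ester hydrolysis)
Why: Williamson O-benzylation of the phenoxide and carboxylate followed by saponification of the benzyl ester leaves only the phenol protected, and no stereocentre is involved.

Step 2
Reactants: 3 3-[4-(benzyloxy)-3-methoxyphenyl]propanoic acid; 4 (4S)-4-benzyl-1,3-oxazolidin-2-one
Product: 6 (4S)-4-benzyl-3-{3-[4-(benzyloxy)-3-methoxyphenyl]propanoyl}-1,3-oxazolidin-2-one, via mixed pivalic anhydride 5 (not isolated)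
Conditions: t-BuCOCl, Et3N, THF, −20 °C; then 4, LiCl, −20 °C → rt
Reagents that add atoms: none
Why: Mixed-anhydride N-acylation of the Evans oxazolidinone (LiCl/Et3N activation) attaches the auxiliary, the only stereocentre being the purchased (S) centre of 4.

Step 3
Reactants: 6 (4S)-4-benzyl-3-{3-[4-(benzyloxy)-3-methoxyphenyl]propanoyl}-1,3-oxazolidin-2-one; 7 1-[3,4-bis(benzyloxy)phenyl]ethan-1-one
Product: 10 (4S)-4-benzyl-3-[(2R)-2-{[4-(benzyloxy)-3-methoxyphenyl]methyl}-4-[3,4-bis(benzyloxy)phenyl]-4-oxobutanoyl]-1,3-oxazolidin-2-one, via imide lithium enolate 8 (not isolated), via ketone lithium enolate 9 (not isolated)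
Conditions: 6 (1.0 equiv) + 7 (1.5 equiv), LiN(iPr)2 (2.6 equiv), THF, −78 °C, 30 min; then Cu(O2CCH(Et)Bu)2 (copper bis(2-ethylhexanoate), 2.6 equiv), THF, −78 °C → rt
Reagents that add atoms: none
Why: Oxidative enolate heterocoupling (Baran type): one-electron oxidation of the mixed lithium enolate aggregate by the divalent copper carboxylate turns one α-carbon into an electrophilic α-carbonyl radical that bonds to the α-carbon of the other enolate, so two natural donor carbons (C8 and C8') are joined, and the new C8' stereocentre is set by the auxiliary because the chelated Z-enolate 8 reacts on the face opposite the 4-benzyl group, as in Evans alkylations, to give the 2R product.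

Step 4
Reactants: 10 (4S)-4-benzyl-3-[(2R)-2-{[4-(benzyloxy)-3-methoxyphenyl]methyl}-4-[3,4-bis(benzyloxy)phenyl]-4-oxobutanoyl]-1,3-oxazolidin-2-one
Product: 12 (3R,4R)-3-{[4-(benzyloxy)-3-methoxyphenyl]methyl}-4-[3,4-bis(benzyloxy)benzoyl]oxolan-2-one, via hydroxymethyl keto imide 11 (not isolated)
Conditions: (CH2O)n (1.3 equiv), K2CO3 (0.3 equiv), DMSO, rt; NH4Cl work-up
Reagents that add atoms: formaldehyde C=O (used as paraformaldehyde)
Why: Proposed new method: base-catalysed aldol hydroxymethylation occurs at the ketone α-CH2 (C8), the imide α-CH being kinetically shielded by allylic 1,3-strain, to give 11, whose hydroxyl acylates itself on the activated imide carbonyl through a five-membered transition state and expels the oxazolidinone, while continued reversible enolisation at C8 equilibrates the lactone to the more stable trans (3R,4R) isomer and so sets C8; the closest known reactions are the formaldehyde/alkali hydroxymethylation–lactonisation of 3-aroylpropanoic acids to 4-aroylbutyrolactones and the alkoxide cleavage of N-acyl oxazolidinones.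

Step 5
Reactants: 12 (3R,4R)-3-{[4-(benzyloxy)-3-methoxyphenyl]methyl}-4-[3,4-bis(benzyloxy)benzoyl]oxolan-2-one
Product: 13 (2R,3R)-2-{[4-(benzyloxy)-3-methoxyphenyl]methyl}-3-{[3,4-bis(benzyloxy)phenyl](hydroxy)methyl}butane-1,4-diol (both carbinol epimers)
Conditions: LiAlH4 (4 equiv), THF, 0 °C → rt; then H2O/15% aq NaOH (Fieser work-up)
Reagents that add atoms: none
Why: Exhaustive LiAlH4 hydride reduction of the lactone and aryl ketone gives the triol, after which C8 and C8' are no longer enolisable, and the C7 carbinol forms as an epimer mixture that converges in the next step.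

Step 6
Reactants: 13 (2R,3R)-2-{[4-(benzyloxy)-3-methoxyphenyl]methyl}-3-{[3,4-bis(benzyloxy)phenyl](hydroxy)methyl}butane-1,4-diol
Product: 14 [(2S,3R,4R)-2-[3,4-bis(benzyloxy)phenyl]-4-{[4-(benzyloxy)-3-methoxyphenyl]methyl}oxolan-3-yl]methanol
Conditions: (1S)-(+)-10-camphorsulfonic acid (0.1 equiv), CH2Cl2, 0 °C, 1–2 h; Et3N quench
Reagents that add atoms: none
Why: Acid-catalysed SN1 cycloetherification: the p-alkoxybenzylic cation from either C7 epimer is captured 5-exo by the C9' hydroxyl (the C9 hydroxyl could only give an oxetane), and the aryl group settles trans to the adjacent cis-related CH2OH and benzyl groups, which sets C7 as (2S); the reaction is kept cold and short to avoid Friedel–Crafts closure to an aryltetralin.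

Step 7
Reactants: 14 [(2S,3R,4R)-2-[3,4-bis(benzyloxy)phenyl]-4-{[4-(benzyloxy)-3-methoxyphenyl]methyl}oxolan-3-yl]methanol
Product: 15 [(2S,3R,4R)-2-[3,4-bis(benzyloxy)phenyl]-4-{[4-(benzyloxy)-3-methoxyphenyl]methyl}oxolan-3-yl]methyl acetate
Conditions: Ac2O, pyridine, DMAP (cat.), CH2Cl2, 0 °C → rt
Reagents that add atoms: acetic anhydride CC(=O)OC(C)=O
Why: DMAP-catalysed O-acylation of the only free hydroxyl (all phenols are still benzylated) gives the primary acetate without touching any stereocentre.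

Step 8
Reactants: 15 [(2S,3R,4R)-2-[3,4-bis(benzyloxy)phenyl]-4-{[4-(benzyloxy)-3-methoxyphenyl]methyl}oxolan-3-yl]methyl acetate
Product: 16 [(2S,3R,4R)-2-(3,4-dihydroxyphenyl)-4-[(4-hydroxy-3-methoxyphenyl)methyl]oxolan-3-yl]methyl acetate
Conditions: H2 (1 atm), Pd/C (10 wt% palladium on carbon), EtOAc, rt, stopped as soon as debenzylation is complete; handled under argon
Reagents that add atoms: none
Why: Catalytic hydrogenolysis cleaves the three aryl benzyl ethers much faster than the cyclic benzylic ether in a neutral, non-protic solvent, leaving the acetate and all three stereocentres untouched.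

**Compound list**

1 | 3-(4-hydroxy-3-methoxyphenyl)propanoic acid (dihydroferulic acid) | COc1cc(CCC(=O)O)ccc1O | starting material
2 | benzyl 3-[4-(benzyloxy)-3-methoxyphenyl]propanoate (formed in the flask) | COc1cc(CCC(=O)OCc2ccccc2)ccc1OCc1ccccc1 | intermediate
3 | 3-[4-(benzyloxy)-3-methoxyphenyl]propanoic acid | COc1cc(CCC(=O)O)ccc1OCc1ccccc1 | intermediate
4 | (4S)-4-benzyl-1,3-oxazolidin-2-one | O=C1N[C@@H](Cc2ccccc2)CO1 | starting material
5 | 3-[4-(benzyloxy)-3-methoxyphenyl]propanoic 2,2-dimethylpropanoic anhydride (formed in the flask) | COc1cc(CCC(=O)OC(=O)C(C)(C)C)ccc1OCc1ccccc1 | intermediate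
6 | (4S)-4-benzyl-3-{3-[4-(benzyloxy)-3-methoxyphenyl]propanoyl}-1,3-oxazolidin-2-one | COc1cc(CCC(=O)N2[C@@H](Cc3ccccc3)COC2=O)ccc1OCc1ccccc1 | intermediate
7 | 1-[3,4-bis(benzyloxy)phenyl]ethan-1-one | CC(=O)c1ccc(OCc2ccccc2)c(OCc2ccccc2)c1 | starting material
8 | lithium (Z)-enolate of 6 (formed in the flask) | [Li+].[O-]/C(=C\Cc1ccc(OCc2ccccc2)c(OC)c1)N1[C@@H](Cc2ccccc2)COC1=O | intermediate
9 | lithium 1-[3,4-bis(benzyloxy)phenyl]ethen-1-olate (formed in the flask) | [Li+].[O-]C(=C)c1ccc(OCc2ccccc2)c(OCc2ccccc2)c1 | intermediate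
10 | (4S)-4-benzyl-3-[(2R)-2-{[4-(benzyloxy)-3-methoxyphenyl]methyl}-4-[3,4-bis(benzyloxy)phenyl]-4-oxobutanoyl]-1,3-oxazolidin-2-one | O=C(C[C@@H](Cc1ccc(OCc2ccccc2)c(OC)c1)C(=O)N1[C@@H](Cc2ccccc2)COC1=O)c1ccc(OCc2ccccc2)c(OCc2ccccc2)c1 | intermediate
11 | (4S)-4-benzyl-3-[(2R)-2-{[4-(benzyloxy)-3-methoxyphenyl]methyl}-3-[3,4-bis(benzyloxy)benzoyl]-4-hydroxybutanoyl]-1,3-oxazolidin-2-one (both C3 epimers, formed in the flask) | O=C(C(CO)[C@@H](Cc1ccc(OCc2ccccc2)c(OC)c1)C(=O)N1[C@@H](Cc2ccccc2)COC1=O)c1ccc(OCc2ccccc2)c(OCc2ccccc2)c1 | intermediate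
12 | (3R,4R)-3-{[4-(benzyloxy)-3-methoxyphenyl]methyl}-4-[3,4-bis(benzyloxy)benzoyl]oxolan-2-one | O=C1OC[C@H](C(=O)c2ccc(OCc3ccccc3)c(OCc3ccccc3)c2)[C@H]1Cc1ccc(OCc2ccccc2)c(OC)c1 | intermediate
13 | (2R,3R)-2-{[4-(benzyloxy)-3-methoxyphenyl]methyl}-3-{[3,4-bis(benzyloxy)phenyl](hydroxy)methyl}butane-1,4-diol (both carbinol epimers) | OC[C@H](Cc1ccc(OCc2ccccc2)c(OC)c1)[C@H](CO)C(O)c1ccc(OCc2ccccc2)c(OCc2ccccc2)c1 | intermediate
14 | [(2S,3R,4R)-2-[3,4-bis(benzyloxy)phenyl]-4-{[4-(benzyloxy)-3-methoxyphenyl]methyl}oxolan-3-yl]methanol | COc1cc(C[C@H]2CO[C@H](c3ccc(OCc4ccccc4)c(OCc4ccccc4)c3)[C@H]2CO)ccc1OCc1ccccc1 | intermediate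
15 | [(2S,3R,4R)-2-[3,4-bis(benzyloxy)phenyl]-4-{[4-(benzyloxy)-3-methoxyphenyl]methyl}oxolan-3-yl]methyl acetate | COc1cc(C[C@H]2CO[C@H](c3ccc(OCc4ccccc4)c(OCc4ccccc4)c3)[C@H]2COC(C)=O)ccc1OCc1ccccc1 | intermediate
16 | [(2S,3R,4R)-2-(3,4-dihydroxyphenyl)-4-[(4-hydroxy-3-methoxyphenyl)methyl]oxolan-3-yl]methyl acetate | COc1cc(C[C@H]2CO[C@H](c3ccc(O)c(O)c3)[C@H]2COC(C)=O)ccc1O | target

**Step count**

Total steps: 8. Longest linear sequence: 8 (1 → 16; 4 and 7 are bought).

**Steps most likely to fail, with fallbacks**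

Step 3 (oxidative heterocoupling). Homodimers of either enolate, over-oxidation of the still-enolisable product and a modest yield are the expected problems, and the facial selectivity is assumed by analogy with Evans alkylations. Fe(acac)3 (trivalent iron) is the obvious oxidant variation. The real fallback sets out from 6 and 7 and returns at 10. Ketone 7 is brominated with PhNMe3Br3 in THF to 2-bromo-1-[3,4-bis(benzyloxy)phenyl]ethan-1-one F1. Imide 6 is deprotonated with NaN(SiMe3)2 in THF at −78 °C to the sodium (Z)-enolate of 6 F2, which is alkylated with F1. This is a two-electron Evans alkylation in which the α-bromo ketone is the acceptor at the α-carbon, and it gives 10 with the same 2R configuration.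

Step 4 (aldol/lactonisation on the imide). Hydrolytic loss of the imide, E1cB opening of the β-acyloxy ketone, double hydroxymethylation or incomplete trans equilibration could intervene. The fallback sets out from 10 and returns at 12. LiOH/H2O2 in THF/H2O at 0 °C removes the auxiliary to give (2R)-2-{[4-(benzyloxy)-3-methoxyphenyl]methyl}-4-[3,4-bis(benzyloxy)phenyl]-4-oxobutanoic acid F3. Its sodium salt is hydroxymethylated with 37% aqueous formaldehyde in dilute NaOH (the classical aroylpropanoic acid procedure; the α-proton of the carboxylate at C8' is not acidic, so the stereocentre is safe) to (2R)-2-{[4-(benzyloxy)-3-methoxyphenyl]methyl}-3-[3,4-bis(benzyloxy)benzoyl]-4-hydroxybutanoic acid F4, which is not isolated. Acidification with HCl closes it to the lactone, and a brief treatment with catalytic DBU in CH2Cl2 completes equilibration to trans 12.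

Step 8 (hydrogenolysis). The product carries a p-hydroxyaryl group on the ring benzylic carbon, so over-reduction to the ring-opened diarylbutane and air oxidation of the catechol are the risks. The fallback sets out from 14 and returns at 16, avoiding hydrogen altogether and reversing the order of the last two operations. BCl3 with pentamethylbenzene as benzyl-cation scavenger in CH2Cl2 at −78 °C removes the three benzyl ethers to give (2S,3R,4R)-2-(3,4-dihydroxyphenyl)-4-[(4-hydroxy-3-methoxyphenyl)methyl]-3-(hydroxymethyl)oxolane F5. Immobilised Candida antarctica lipase B with vinyl acetate in THF then acetylates only the primary aliphatic hydroxyl (phenols are not substrates) to give 16.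

**Further compounds**

F1 | step 3 | 2-bromo-1-[3,4-bis(benzyloxy)phenyl]ethan-1-one | O=C(CBr)c1ccc(OCc2ccccc2)c(OCc2ccccc2)c1
F2 | step 3 | sodium (Z)-enolate of 6 | [Na+].[O-]/C(=C\Cc1ccc(OCc2ccccc2)c(OC)c1)N1[C@@H](Cc2ccccc2)COC1=O
F3 | step 4 | (2R)-2-{[4-(benzyloxy)-3-methoxyphenyl]methyl}-4-[3,4-bis(benzyloxy)phenyl]-4-oxobutanoic acid | O=C(C[C@@H](Cc1ccc(OCc2ccccc2)c(OC)c1)C(=O)O)c1ccc(OCc2ccccc2)c(OCc2ccccc2)c1
F4 | step 4 | (2R)-2-{[4-(benzyloxy)-3-methoxyphenyl]methyl}-3-[3,4-bis(benzyloxy)benzoyl]-4-hydroxybutanoic acid (both C3 epimers) | O=C(C(CO)[C@@H](Cc1ccc(OCc2ccccc2)c(OC)c1)C(=O)O)c1ccc(OCc2ccccc2)c(OCc2ccccc2)c1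
F5 | step 8 | (2S,3R,4R)-2-(3,4-dihydroxyphenyl)-4-[(4-hydroxy-3-methoxyphenyl)methyl]-3-(hydroxymethyl)oxolane | COc1cc(C[C@H]2CO[C@H](c3ccc(O)c(O)c3)[C@H]2CO)ccc1O
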